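- In a one-step world the ratio of two products stands still from the first minute. Dusk's does not: target over other capture product reads 1.31 at 1.33 h and 2.08 at 15.0 h. The gas starts out of solution, so suppose target needs it dissolved.

| setting | spring | dusk | flask |
|---|---|---|---|
| starting material | 0.13 M | 0.30 M | 0.20 M |
| second nucleophile | 0.30 M | 0.30 M | 0.300 M |
| gas | 51 mM (held) | 51 mM (held) | 51 mM (held) |
| remark | run made earlier | run made earlier |  |
| time |  |  | 20 h |

- spring (time / h: target / %, other capture product / %): 3.00: 41.9, 18.0; 6.00: 54.0, 19.9; 10.0: 55.9, 20.9; 12.0: 56.4, 21.3; 15.0: 56.5, 20.8
- dusk (time / h: target / %, other capture product / %): 1.33: 14.3, 10.9; 4.00: 31.3, 17.0; 8.00: 38.2, 18.3; 12.0: 39.3, 18.1; 15.0: 38.7, 18.6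

(scatter of a reading: 0.5 percentage points)

- at the start none of the gas is in solution

* share of target in target plus other capture product at 10 min
* share of target in target plus other capture product at 1.5 h
* share of target in target plus other capture product at 20 h

- Turn the time first. By hand, the ratio stops moving when the products stop growing. Spring's target goes from 56.4 % at 12.0 h to 56.5 % at 15.0 h, a step inside the scatter, so expect the plateau at 20 h.
- Turn the starting material next. The last readings give 2.72 in spring and 2.08 in dusk, lower at the higher charge. Place the flask between them in proportion to its charge, which gives 2.45. Call this the capture ratio, target over other capture product on the plateau. As my own reckoning, that is an end share of 71.1 %.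
- Turn the second nucleophile last. No run changed it, so reckon by hand: let both products come from one short-lived intermediate held at a steady low level (the steady-state picture). Each product then gains in step with its partner, so, with the course of the dissolved gas held the same, the capture ratio goes as one over [second nucleophile].
- The forecast gives 26 % (15 % to 38 %), 60 % (55 % to 65 %) and 70.7 % (69.3 % to 72 %), on the ground that “it dissolves slowly”. My end share stands slightly above its figure, inside its range.
- The flask gives 30.8 %, 60.4 % and 70.6 %, each inside the forecast's range. Its capture ratio is 2.40 against my 2.45, and running the flask on to 200 h leaves its end share in place.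

    starting material ⇌ intermediate (K = 0.0150, k = 4.20 × 10⁻⁴ s⁻¹)
    first nucleophile + intermediate → target (k = 0.390 L mol⁻¹ s⁻¹)
    second nucleophile + intermediate → other capture product (k = 0.0110 L mol⁻¹ s⁻¹)
    gas ⇌ first nucleophile, rate k4*(csat - [first nucleophile]) (kL = 3.00 × 10⁻⁴ s⁻¹)
    2 starting material → homo dimer (k = 2.80 × 10⁻⁴ L mol⁻¹ s⁻¹)

- Now take the neighbour with 1.2 M of second nucleophile, 4.00 times the flask's 0.300 M. Divide the capture ratio by that factor to get 0.614, an end share of 38.0 %. At 20.0 h this neighbour holds 28.8 % target and 47.7 % other capture product, a share of 37.7 %.

(The runs were computed with constants of no real substance.)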